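## Analysis of the target

The target 24 (C26H44O6) is a cyclohexa-1,4-diene with a fifteen-carbon chain. Ring atoms are labelled C1 (bears the chain), C2 (=CH), C3 (CH–OH), C4 (=CH), C5 (C–OMe) and C6 (CH–OAc); the chain is C1′ (CH2), C2′ (CH–OAc), then n-tridecyl. The double bonds are C1=C2 and C4=C5, so C3 and C6 are both doubly allylic sp3 carbons that carry oxygen. There are three stereocentres: C3 (R) and C6 (S), whose oxygens are cis across the ring, and C2′ (R), which is insulated from the ring by C1′ and cannot relay or receive stereochemical information. Loss of water from C3 or of acetic acid from C6 gives an anisole, the methyl enol ether is acid-labile, and three secondary oxygens must end up differentiated (O3 free, O6 and O2′ acetylated). The difficulty is to set C3 and C6 in the absolute sense independently of C2′ and to carry out every protecting-group operation without aromatising the ring. The strategy rests on C5: it is the one ring carbon that is sp2 in 24, bears a heteroatom, and can carry an extra carboxyl group that later leaves as CO2 while C4=C5 forms. While C5 is quaternary the ring is an ordinary cyclohexene that cannot aromatise, and C4–C5 can be brought in as an α-oxygenated acrylate.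

## Retrosynthetic reasoning

**24 ⇒ 23.** The C4=C5 enol ether is traced back to a C5 carbon bearing OMe and CO2H next to the C4 methylene. This is the last disconnection because 24 is the only aromatisable compound of the route; every earlier intermediate has a quaternary C5. The forward reaction must remove the carboxyl as a radical leaving group and take the hydrogen from C4, not from C6.

**23 ⇒ 22 ⇒ 21 ⇒ 20 ⇒ 19 ⇒ 18.** These are oxygen-differentiation steps. The carboxyl is masked as an allyl ester and O3 as an allyl carbonate, so one neutral palladium-catalysed allyl transfer frees both after the acetates are in place. No hindered ester has to be saponified and no silyl ether has to be removed selectively beside another. The O6 and O2′ silyl ethers come from the diene and are exchanged for acetates (21, 22) while C5 is still quaternary, so fluoride and acylation conditions pose no aromatisation risk. The C5 methyl ether (20) is made from the tertiary hydroxyl of 19 without base, because an alkoxide at O5 would sit next to a silyl ether and cis-1,3 to a carbonate.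

**18 ⇒ 17.** The hydroxy ester is the alcoholysis product of a spiro acyl acetal. The acetal oxygen on C5 is the future methoxy oxygen, the lactone carbonyl is the future CO2, and the cleaved acetal carbon returns as 2.

**17 ⇒ 16 + 5.** The cyclohexene is cut at C5–C6 and C3–C4. A Diels–Alder adduct keeps its alkene between the internal diene carbons, so C1=C2 identifies C6–C1–C2–C3 as the diene and C4–C5 as the dienophile. This partition makes C5 quaternary and turns both diene termini into the oxygenated stereocentres, which are cis by E,E geometry. The other partition, with C1–C2 as a dienophile, would give the labile 1,4-diene at once. The forward reaction must be regioselective (C6 to C5), facially selective on 5, and exo with respect to the lactone carbonyl.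

**5 ⇒ 4 ⇒ 3 ⇒ 1 + 2.** The exocyclic alkene comes from bromination and elimination of the cis acetal of 1 with 2. The original lactic acid centre is sacrificed after it has fixed the acetal centre.

**16 ⇒ 15 ⇒ 13 + 14.** The dienol silyl ether is the γ-enolisation product of enal 15. Its C2–C3 bond is cut by cross-metathesis into the 2-substituted acrolein 13 and the symmetric diacetate 14. This fixes connectivity unambiguously, which a crossed aldol between two enolisable aldehydes would not.

**13 ⇒ 12 ⇒ 11 ⇒ 9 ⇒ 8 ⇒ 6.** The α-methylene group comes from a Mannich-type methylenation of aldehyde 12. Aldehyde 12 comes from hydroboration and oxidation of the silylated homoallylic alcohol 9. The C2′ stereocentre is set by reagent-controlled allylation of 6.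

## Alternatives that were turned down

**Alternative 1:** Disconnection at C1–C6 and C2–C3, with the side-chain alkyne C1≡C2 as dienophile and C3=C4–C5=C6 as a trioxygenated diene, the two joined by a diisopropylsilylene bridge from O2′ to O6. Heating, or [Rh(cod)Cl]2 with AgSbF6 (a cationic univalent rhodium catalyst), would close the carbocycle and a seven-membered silaketal in one intramolecular [4+2] step to the bicyclic silaketal A1.
- For: A1 already holds both ring double bonds, the enol ether and a differentiated O3. It needs no tertiary-alcohol methylation and no decarboxylation, so it is clearly shorter.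
- Against: an unactivated alkyne and an electron-rich diene are electronically mismatched, so the thermal reaction needs temperatures at which A1 can aromatise by losing a silanol. The cationic rhodium alternative is Lewis acidic toward silyl enol ethers. Induction from C2′ to C6 must pass through a flexible seven-membered tether. The diene needs defined geometry at both ends. All later steps (tether removal, two acetylations, desilylation) run on the aromatisable diene.
- Comparison: Alternative 1 is stronger on step economy. The chosen route offers intermediates that cannot aromatise until the last step and reagent control that does not depend on C2′.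

**Alternative 2:** Disconnection of C4=C5 between a methyl ester carbon (C5) and a terminal vinyl carbon (C4) in an open chain that already carries C3, C6 and C2′ as silyl ethers. The ethylidene reagent from TiCl4, Zn, catalytic PbCl2, TMEDA and CH3CHBr2 (low-valent titanium) would exchange with the vinyl group and the resulting titanium alkylidene would olefinate the ester, giving the tris-silylated ring A2.
- For: the ester methoxy becomes the enol ether methoxy at no cost, and the three stereocentres can be set by predictable acyclic methods.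
- Against: direct ethylidenation of the ester competes with ring closure. The substrate has a skipped diene with a doubly allylic silyloxy carbon exposed to a Lewis-acidic, strongly reducing mixture used in large excess. A2 is the aromatisable diene and still needs three protecting-group exchanges.
- Comparison: Alternative 2 is as strong or stronger on stereochemical predictability. The chosen route offers convergence (ring and three stereocentres in one step) and only one operation on the labile diene.

**Alternative 3:** Disconnection of the C1–C6 bond between a C1 vinyl iodide and a C6 aldehyde, the C3–C6 segment with its enol ether coming from a 4-methoxybutenolide. CrCl2 with catalytic NiCl2 (divalent chromium, divalent nickel) and a chiral oxazoline–sulfonamide ligand would give the ring A3 with a free C6 hydroxyl.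
- For: A3 is the closest of all key-step products to 24, with O6 free for acetylation, and ring closure by vinylchromium addition is well known.
- Against: the aldehyde is an α-methoxy enal, deactivated and prone to isomerise. The ligand must override the existing C3 centre. The ring is formed as a chromium alkoxide of an aromatisable diene under Lewis-acidic conditions. The geometrically pure trisubstituted vinyl iodide needs a long linear sequence.
- Comparison: Alternative 3 is stronger on the number of steps after ring closure. The chosen route sets C3 and C6 together in a single suprafacial event and keeps the ring robust through all oxygen manipulations.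

Key step: step 11

## Route

Remarks on the chemistry:
- Ring and chain labels (C1–C6, C1′, C2′) are those defined in the analysis; CIP descriptors in names follow systematic numbering.
- (−)-B-Allyldiisopinocampheylborane, with isopinocampheyl groups from (+)-α-pinene, is taken as a purchased pentane solution and is assumed to add to the Si face of an unbranched aldehyde, as is usual for this reagent.
- The configuration at the brominated carbon of 4 is lost in step 3 and is of no consequence.
- Compound 14 is the commercial (Z)-diacetate.

Step 1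
Reactants: 1 (S)-lactic acid; 2 pivalaldehyde
Product: 3 (2S,5S)-2-tert-butyl-5-methyl-1,3-dioxolan-4-one
Conditions: TsOH·H2O (cat.), H2SO4 (cat.), pentane, reflux, Dean–Stark; recrystallisation at low temperature
Reagents that add atoms: none
Why: Acid-catalysed acetalisation with azeotropic water removal; the cis-2,5 acetal is favoured and is enriched by crystallisation, so the lactic acid centre fixes the new acetal centre as (S).

Step 2
Reactants: 3 (2S,5S)-2-tert-butyl-5-methyl-1,3-dioxolan-4-one
Product: 4 (2R,5R)-5-bromo-2-tert-butyl-5-methyl-1,3-dioxolan-4-one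
Conditions: NBS, AIBN (cat.), CCl4, reflux
Reagents that add atoms: N-bromosuccinimide, O=C1CCC(=O)N1Br
Why: Wohl–Ziegler radical bromination at the only captodatively activated C–H; the acetal centre is untouched and from here on carries the chirality alone.

Step 3
Reactants: 4 (2R,5R)-5-bromo-2-tert-butyl-5-methyl-1,3-dioxolan-4-one
Product: 5 (2S)-2-tert-butyl-5-methylidene-1,3-dioxolan-4-one
Conditions: DBU, Et2O, 0 °C to rt
Reagents that add atoms: none
Why: E2 dehydrobromination toward the methyl group, the only source of β-hydrogen; the polymerisable acrylate should be used at once.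

Step 4
Reactants: 6 tetradecanal
Product: 8 (4R)-heptadec-1-en-4-ol, via diisopinocampheylborinate 7 (not isolated)
Conditions: (−)-Ipc2B(allyl), Et2O, −78 °C; then NaOH, H2O2, 0 °C to rt
Reagents that add atoms: (−)-B-allyldiisopinocampheylborane, C=CCB([C@@H]1C[C@@H]2C[C@@H](C2(C)C)[C@H]1C)[C@@H]1C[C@@H]2C[C@@H](C2(C)C)[C@H]1C
Why: Brown allylboration through a chair-like six-membered (Zimmerman–Traxler) transition state; the isopinocampheyl groups direct the allyl group to the Si face of the aldehyde, which sets C2′ as (R).

Step 5
Reactants: 8 (4R)-heptadec-1-en-4-ol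
Product: 9 tert-butyl{[(4R)-heptadec-1-en-4-yl]oxy}dimethylsilane
Conditions: TBSCl, imidazole, DMF, rt
Reagents that add atoms: tert-butyldimethylsilyl chloride, CC(C)(C)[Si](C)(C)Cl
Why: Standard silylation of a secondary alcohol; the silyl ether prevents lactol formation once the aldehyde is made.

Step 6
Reactants: 9 tert-butyl{[(4R)-heptadec-1-en-4-yl]oxy}dimethylsilane
Product: 11 (4R)-4-[(tert-butyldimethylsilyl)oxy]heptadecan-1-ol, via B-alkyl-9-borabicyclononane 10 (not isolated)
Conditions: 9-BBN, THF, 0 °C to rt; then NaOH, H2O2, 0 °C to rt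
Reagents that add atoms: hydrogen peroxide, OO
Why: Anti-Markovnikov hydroboration of the terminal alkene by the bulky borane, then oxidation of the C–B bond with retention.

Step 7
Reactants: 11 (4R)-4-[(tert-butyldimethylsilyl)oxy]heptadecan-1-ol
Product: 12 (4R)-4-[(tert-butyldimethylsilyl)oxy]heptadecanal
Conditions: TEMPO (cat.), PhI(OAc)2, CH2Cl2, rt
Reagents that add atoms: none
Why: Oxoammonium-mediated oxidation of a primary alcohol that stops at the aldehyde and leaves the silyl ether alone.

Step 8
Reactants: 12 (4R)-4-[(tert-butyldimethylsilyl)oxy]heptadecanal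
Product: 13 (4R)-4-[(tert-butyldimethylsilyl)oxy]-2-methylideneheptadecanal
Conditions: aq. CH2O (37%), pyrrolidine (10 mol%), propionic acid (10 mol%), i-PrOH, 45 °C
Reagents that add atoms: formaldehyde, C=O
Why: Organocatalytic Mannich-type α-methylenation: the enamine of 12 adds to the formaldehyde-derived iminium ion and the amine is then eliminated; formaldehyde cannot act as the donor.

Step 9
Reactants: 13 (4R)-4-[(tert-butyldimethylsilyl)oxy]-2-methylideneheptadecanal; 14 (Z)-but-2-ene-1,4-diyl diacetate
Product: 15 (2E)-4-acetoxy-2-{(2R)-2-[(tert-butyldimethylsilyl)oxy]pentadecyl}but-2-enal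
Conditions: 14 (3 equiv), RuCl2(H2IMes)(=CH–C6H4-2-O-i-Pr) (second-generation Hoveyda–Grubbs catalyst, 5 mol%), CH2Cl2, 40 °C
Reagents that add atoms: none
Why: Olefin cross-metathesis of a 2-substituted acrolein, which does not homodimerise, with a symmetric allylic diacetate, as known for methacrolein; the geometry of the new alkene is irrelevant because it becomes a single bond in step 10.

Step 10
Reactants: 15 (2E)-4-acetoxy-2-{(2R)-2-[(tert-butyldimethylsilyl)oxy]pentadecyl}but-2-enal
Product: 16 (1E,3E)-4-[(tert-butyldimethylsilyl)oxy]-3-{(2R)-2-[(tert-butyldimethylsilyl)oxy]pentadecyl}buta-1,3-dien-1-yl acetate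
Conditions: TBSOTf, Et3N, Et2O, 0 °C to rt
Reagents that add atoms: tert-butyldimethylsilyl triflate, CC(C)(C)[Si](C)(C)OS(=O)(=O)C(F)(F)F
Why: Soft enolisation: O-silylation of the s-trans enal and γ-deprotonation at the acetoxymethylene give the dienol silyl ether. The s-trans enal places the silyloxy group outside, and allylic 1,3-strain in the deprotonation places the acetoxy group outside. C1′ is not conjugated with the carbonyl and cannot compete.

Step 11
Reactants: 16 (1E,3E)-4-[(tert-butyldimethylsilyl)oxy]-3-{(2R)-2-[(tert-butyldimethylsilyl)oxy]pentadecyl}buta-1,3-dien-1-yl acetate; 5 (2S)-2-tert-butyl-5-methylidene-1,3-dioxolan-4-one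
Product: 17 (2S,5R,6S,9S)-2-tert-butyl-6-[(tert-butyldimethylsilyl)oxy]-7-{(2R)-2-[(tert-butyldimethylsilyl)oxy]pentadecyl}-4-oxo-1,3-dioxaspiro[4.5]dec-7-en-9-yl acetate (ring labels: acetate at C3, spiro centre C5, silyl ether at C6; O3, O5 and O6 mutually cis, lactone carbonyl trans to them)
Conditions: 5 (1.5 equiv), BHT (cat.), toluene, 90 °C, sealed tube
Reagents that add atoms: none
Why: A concerted, asynchronous normal-demand [4+2] cycloaddition between the s-cis diene 16 and the captodative exocyclic alkene of 5; the closest known reaction type is the thermal Diels–Alder reaction of 5-methylene-1,3-dioxolan-4-ones with oxygenated acyclic dienes. The one new ring, the cyclohexene, closes intermolecularly by suprafacial–suprafacial union of the diene termini with the alkene (bonds C5–C6 and C3–C4), and C5 becomes a spiro centre. Regiochemistry: the silyloxy group on C6 is a much stronger donor than the acetoxy group on C3 or the alkyl group on C1, so the larger HOMO coefficient lies at C3, which bonds to the methylene carbon C4, and C6 bonds to C5. C3 and C6: both oxygens sit on the outside (E) positions of the diene termini and so end up cis. C5: the tert-butyl group on the acetal carbon shields one face of the flat dioxolanone, and C6 bonds to C5 anti to it. The absolute configuration of C3 and C6 depends on which diene face is presented, that is on exo against endo; this dienophile class places its ring oxygen, not the lactone carbonyl, under the diene, which with the (S) acetal gives O5 cis to O3 and O6 and the C3/C6 configuration of 24. The C2′ centre is two atoms away from the diene and should not interfere. The step needs regio-, facial and exo selectivity, secured respectively by the donor hierarchy, the tert-butyl acetal and the intrinsic carbonyl-exo preference of the spiro acetal.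

Step 12
Reactants: 17 spiro adduct
Product: 18 prop-2-en-1-yl (1R,2S,5S)-2-[(tert-butyldimethylsilyl)oxy]-3-{(2R)-2-[(tert-butyldimethylsilyl)oxy]pentadecyl}-1,5-dihydroxycyclohex-3-ene-1-carboxylate
Conditions: allyl alcohol/THF, NaOCH2CH=CH2 (0.3 equiv, from NaH), 0 °C to rt
Reagents that add atoms: allyl alcohol, C=CCO
Why: Alkoxide attack on the activated acyl-acetal carbonyl opens the dioxolanone; the hemiacetal collapses to 2 and the tertiary C5 hydroxyl, and the C3 acetate is transesterified in the same pot. The carboxyl is trans to O3, so no lactone can form.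

Step 13
Reactants: 18 allyl ester diol
Product: 19 prop-2-en-1-yl (1R,2S,5S)-2-[(tert-butyldimethylsilyl)oxy]-3-{(2R)-2-[(tert-butyldimethylsilyl)oxy]pentadecyl}-1-hydroxy-5-{[(prop-2-en-1-yloxy)carbonyl]oxy}cyclohex-3-ene-1-carboxylate
Conditions: AllocCl, pyridine, DMAP (cat.), CH2Cl2, 0 °C
Reagents that add atoms: allyl chloroformate, C=CCOC(Cl)=O
Why: Chemoselective acylation of the secondary allylic O3 hydroxyl; the tertiary α-hydroxy ester hydroxyl is too hindered and too electron-poor to react.

Step 14
Reactants: 19 O3 allyl carbonate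
Product: 20 prop-2-en-1-yl (1R,2S,5S)-2-[(tert-butyldimethylsilyl)oxy]-3-{(2R)-2-[(tert-butyldimethylsilyl)oxy]pentadecyl}-1-methoxy-5-{[(prop-2-en-1-yloxy)carbonyl]oxy}cyclohex-3-ene-1-carboxylate
Conditions: MeOTf, 2,6-di-tert-butyl-4-methylpyridine, CH2Cl2, 40 °C
Reagents that add atoms: methyl triflate, COS(=O)(=O)C(F)(F)F
Why: SN2 methyl transfer to the neutral tertiary alcohol with a hindered, non-nucleophilic proton scavenger; no alkoxide is formed, so neither silyl migration from O6 nor attack on the O3 carbonate can occur.

Step 15
Reactants: 20 C5 methyl ether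
Product: 21 prop-2-en-1-yl (1R,2S,5S)-2-hydroxy-3-[(2R)-2-hydroxypentadecyl]-1-methoxy-5-{[(prop-2-en-1-yloxy)carbonyl]oxy}cyclohex-3-ene-1-carboxylate
Conditions: HF·pyridine, THF, 0 °C to rt (aq. HF/MeCN if the C6 ether lags)
Reagents that add atoms: none
Why: Fluoride-driven cleavage of both silyl ethers; the carbonate, ester and methyl ether are inert, and the ring cannot aromatise because C5 is quaternary.

Step 16
Reactants: 21 diol
Product: 22 prop-2-en-1-yl (1R,2S,5S)-2-acetoxy-3-[(2R)-2-acetoxypentadecyl]-1-methoxy-5-{[(prop-2-en-1-yloxy)carbonyl]oxy}cyclohex-3-ene-1-carboxylate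
Conditions: Ac2O, pyridine, DMAP (cat.), CH2Cl2, rt
Reagents that add atoms: acetic anhydride, CC(=O)OC(C)=O
Why: DMAP-catalysed acetylation of both secondary hydroxyls, including the hindered one at C6; O3 is blocked as its carbonate.

Step 17
Reactants: 22 diacetate
Product: 23 (1R,2S,5S)-2-acetoxy-3-[(2R)-2-acetoxypentadecyl]-5-hydroxy-1-methoxycyclohex-3-ene-1-carboxylic acid
Conditions: Pd(PPh3)4 (5 mol%), morpholine, THF, 0 °C to rt; aq. NaH2PO4 work-up
Reagents that add atoms: none
Why: Tsuji–Trost allyl transfer: zerovalent palladium ionises the two unsubstituted allyl groups, morpholine traps them, and the O3 carbonate loses CO2. The ring allylic esters at C3 and C6 lie on a trisubstituted alkene next to the quaternary C5 and should ionise far more slowly.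

Step 18
Reactants: 23 hydroxy acid
Product: 24 (1S,4R)-2-[(2R)-2-(acetyloxy)pentadecyl]-4-hydroxy-6-methoxycyclohexa-2,5-dien-1-yl acetate
Conditions: 9-mesitylacridine (10 mol%), Co(dmgH)2(py)Cl (5 mol%), CH2Cl2, 400 nm LED, 25 °C, Ar
Reagents that add atoms: none
Why: Proposed new method: the hydrogen-bonded acid–acridine complex should undergo photoinduced proton-coupled electron transfer to an acyloxyl radical that loses CO2 to give the tertiary α-methoxy radical at C5; the divalent cobalt cobaloxime, formed from the trivalent cobalt precatalyst, should then remove a β-hydrogen from the open C4 methylene and not from the acetoxy-bearing C6 methine, giving the enol ether, while the cobalt hydride and the acridinyl radical release H2; the closest known reaction types are the acridine/cobaloxime dehydrodecarboxylation of aliphatic acids to alkenes and the photoredox/cobaloxime decarboxylative elimination of N-acyl amino acids to enamides.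

## Compound list

1 | (S)-lactic acid | C[C@H](O)C(=O)O | starting material
2 | pivalaldehyde | CC(C)(C)C=O | starting material
3 | (2S,5S)-2-tert-butyl-5-methyl-1,3-dioxolan-4-one | C[C@@H]1O[C@H](C(C)(C)C)OC1=O | intermediate
4 | (2R,5R)-5-bromo-2-tert-butyl-5-methyl-1,3-dioxolan-4-one (Br trans to tert-butyl expected) | C[C@]1(Br)O[C@H](C(C)(C)C)OC1=O | intermediate
5 | (2S)-2-tert-butyl-5-methylidene-1,3-dioxolan-4-one | C=C1O[C@H](C(C)(C)C)OC1=O | intermediate
6 | tetradecanal | CCCCCCCCCCCCCC=O | starting material
7 | (4R)-heptadec-1-en-4-yl diisopinocampheylborinate | CCCCCCCCCCCCC[C@H](CC=C)OB([C@@H]1C[C@@H]2C[C@@H](C2(C)C)[C@H]1C)[C@@H]1C[C@@H]2C[C@@H](C2(C)C)[C@H]1C | intermediate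
8 | (4R)-heptadec-1-en-4-ol | CCCCCCCCCCCCC[C@H](CC=C)O | intermediate
9 | tert-butyl{[(4R)-heptadec-1-en-4-yl]oxy}dimethylsilane | CCCCCCCCCCCCC[C@H](CC=C)O[Si](C)(C)C(C)(C)C | intermediate
10 | 9-{(4S)-4-[(tert-butyldimethylsilyl)oxy]heptadecyl}-9-borabicyclo[3.3.1]nonane | CCCCCCCCCCCCC[C@H](CCCB1C2CCCC1CCC2)O[Si](C)(C)C(C)(C)C | intermediate
11 | (4R)-4-[(tert-butyldimethylsilyl)oxy]heptadecan-1-ol | CCCCCCCCCCCCC[C@H](CCCO)O[Si](C)(C)C(C)(C)C | intermediate
12 | (4R)-4-[(tert-butyldimethylsilyl)oxy]heptadecanal | CCCCCCCCCCCCC[C@H](CCC=O)O[Si](C)(C)C(C)(C)C | intermediate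
13 | (4R)-4-[(tert-butyldimethylsilyl)oxy]-2-methylideneheptadecanal | CCCCCCCCCCCCC[C@H](CC(=C)C=O)O[Si](C)(C)C(C)(C)C | intermediate
14 | (Z)-but-2-ene-1,4-diyl diacetate | CC(=O)OC/C=C\COC(C)=O | starting material
15 | (2E)-4-acetoxy-2-{(2R)-2-[(tert-butyldimethylsilyl)oxy]pentadecyl}but-2-enal | CCCCCCCCCCCCC[C@H](C/C(C=O)=C\COC(C)=O)O[Si](C)(C)C(C)(C)C | intermediate
16 | (1E,3E)-4-[(tert-butyldimethylsilyl)oxy]-3-{(2R)-2-[(tert-butyldimethylsilyl)oxy]pentadecyl}buta-1,3-dien-1-yl acetate | CCCCCCCCCCCCC[C@H](C/C(=C\O[Si](C)(C)C(C)(C)C)/C=C/OC(C)=O)O[Si](C)(C)C(C)(C)C | intermediate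
17 | (2S,5R,6S,9S)-2-tert-butyl-6-[(tert-butyldimethylsilyl)oxy]-7-{(2R)-2-[(tert-butyldimethylsilyl)oxy]pentadecyl}-4-oxo-1,3-dioxaspiro[4.5]dec-7-en-9-yl acetate | CCCCCCCCCCCCC[C@H](CC1=C[C@@H](OC(C)=O)C[C@@]2(O[C@H](C(C)(C)C)OC2=O)[C@H]1O[Si](C)(C)C(C)(C)C)O[Si](C)(C)C(C)(C)C | intermediate
18 | prop-2-en-1-yl (1R,2S,5S)-2-[(tert-butyldimethylsilyl)oxy]-3-{(2R)-2-[(tert-butyldimethylsilyl)oxy]pentadecyl}-1,5-dihydroxycyclohex-3-ene-1-carboxylate | CCCCCCCCCCCCC[C@H](CC1=C[C@@H](O)C[C@](O)(C(=O)OCC=C)[C@H]1O[Si](C)(C)C(C)(C)C)O[Si](C)(C)C(C)(C)C | intermediate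
19 | prop-2-en-1-yl (1R,2S,5S)-2-[(tert-butyldimethylsilyl)oxy]-3-{(2R)-2-[(tert-butyldimethylsilyl)oxy]pentadecyl}-1-hydroxy-5-{[(prop-2-en-1-yloxy)carbonyl]oxy}cyclohex-3-ene-1-carboxylate | CCCCCCCCCCCCC[C@H](CC1=C[C@@H](OC(=O)OCC=C)C[C@](O)(C(=O)OCC=C)[C@H]1O[Si](C)(C)C(C)(C)C)O[Si](C)(C)C(C)(C)C | intermediate
20 | prop-2-en-1-yl (1R,2S,5S)-2-[(tert-butyldimethylsilyl)oxy]-3-{(2R)-2-[(tert-butyldimethylsilyl)oxy]pentadecyl}-1-methoxy-5-{[(prop-2-en-1-yloxy)carbonyl]oxy}cyclohex-3-ene-1-carboxylate | CCCCCCCCCCCCC[C@H](CC1=C[C@@H](OC(=O)OCC=C)C[C@](OC)(C(=O)OCC=C)[C@H]1O[Si](C)(C)C(C)(C)C)O[Si](C)(C)C(C)(C)C | intermediate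
21 | prop-2-en-1-yl (1R,2S,5S)-2-hydroxy-3-[(2R)-2-hydroxypentadecyl]-1-methoxy-5-{[(prop-2-en-1-yloxy)carbonyl]oxy}cyclohex-3-ene-1-carboxylate | CCCCCCCCCCCCC[C@H](CC1=C[C@@H](OC(=O)OCC=C)C[C@](OC)(C(=O)OCC=C)[C@H]1O)O | intermediate
22 | prop-2-en-1-yl (1R,2S,5S)-2-acetoxy-3-[(2R)-2-acetoxypentadecyl]-1-methoxy-5-{[(prop-2-en-1-yloxy)carbonyl]oxy}cyclohex-3-ene-1-carboxylate | CCCCCCCCCCCCC[C@H](CC1=C[C@@H](OC(=O)OCC=C)C[C@](OC)(C(=O)OCC=C)[C@H]1OC(C)=O)OC(C)=O | intermediate
23 | (1R,2S,5S)-2-acetoxy-3-[(2R)-2-acetoxypentadecyl]-5-hydroxy-1-methoxycyclohex-3-ene-1-carboxylic acid | CCCCCCCCCCCCC[C@H](CC1=C[C@@H](O)C[C@](OC)(C(=O)O)[C@H]1OC(C)=O)OC(C)=O | intermediate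
24 | (1S,4R)-2-[(2R)-2-(acetyloxy)pentadecyl]-4-hydroxy-6-methoxycyclohexa-2,5-dien-1-yl acetate | CCCCCCCCCCCCC[C@H](CC1=C[C@@H](O)C=C(OC)[C@H]1OC(C)=O)OC(C)=O | target

## Step count and least certain steps

Total: 18 steps. Longest linear sequence: 15 steps (6 to 24, steps 4–18); the dienophile branch is 3 steps (1 to 5).

**Step 18 (bears the label "Proposed new method:").**
- What may go wrong: hydrogen removal from C6 instead of C4 would give the conjugated isomer. The excited acridine or the cobalt radical may abstract the doubly allylic hydrogens at C3 or C6 of the product, followed by loss of water or acetic acid and aromatisation. The α-methoxy radical may be oxidised to an oxocarbenium ion that loses a proton unselectively.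
- Fallback (known chemistry), from 23 to 24: the acid is converted with 2,2′-dithiobis(pyridine N-oxide) and Bu3P, in the dark, into the N-acyloxypyridine-2-thione (Barton) ester F1; this reagent tolerates the free hydroxyl. Visible-light photolysis of F1 at 0 °C with PhSeSePh gives, by radical decarboxylation and selenium transfer, the C5 phenyl selenide F2 as a mixture of C5 epimers. Oxidation with mCPBA at −78 °C and warming with i-Pr2NH should then give 24 by selenoxide syn-elimination; elimination toward the oxygen-bearing C6 is disfavoured, and the amine scavenges the selenenic acid.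

**Step 11 (key step).**
- What may go wrong: erosion of exo selectivity, since the carbonyl-endo topology delivers the opposite C3/C6 pair. Regiochemical leakage, because the C1 alkyl and C3 acetoxy groups both oppose the silyloxy directing effect. Polymerisation of 5 or thermal desilylation of 16 before cycloaddition.
- Fallback if the carbonyl-endo topology dominates, from 16 to 24: the mirror-image auxiliary is used so that the endo topology becomes productive. (R)-Lactic acid and 2 give, by the operations of steps 1–3, the (2R,5R)-acetal F3, its bromide F4 and the (R)-dienophile F5. Cycloaddition of F5 with 16 through the carbonyl-endo transition state gives the spiro adduct F6, which has the same C3/C6 configuration as 17 but is epimeric at C5. The operations of steps 12–17 carry it through the C5-epimeric allyl ester diol F7, carbonate F8, methyl ether F9, diol F10, diacetate F11 and hydroxy acid F12. The conditions of step 18 (or its fallback) erase C5 and give 24. In this series the carboxyl is cis to O3, so acidic work-ups are avoided to prevent lactonisation.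

**Step 14.**
- What may go wrong: incomplete methylation of the hindered, inductively deactivated tertiary hydroxyl, and on forcing, alkylation of the carbonate carbonyl or loss of a silyl ether.
- Fallback, from 18 to 20: 18 is silylated at O3 (TESCl, imidazole) to the triethylsilyl ether F13, whose alkoxide can be used safely. KN(SiMe3)2 and MeOTf in THF at −78 °C give the C5 methyl ether F14. PPTS in MeOH at 0 °C removes only the triethylsilyl group to give the O3 alcohol F15, and the conditions of step 13 return 20.

**Step 9.**
- What may go wrong: sluggish cross-metathesis of the hindered 1,1-disubstituted enal, with catalyst decay while 14 merely scrambles.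
- Fallback, from 12 to 15 (bypassing 13): ozonolysis of 14 (O3, CH2Cl2, −78 °C; Me2S) gives acetoxyacetaldehyde F16. Pyrrolidine/benzoic acid-catalysed cross-aldol condensation of 12 (the better enamine donor) with an excess of F16 (the more electrophilic acceptor) gives 15.

## Further compounds

F1 | step 18 | 2-thioxopyridin-1(2H)-yl (1R,2S,5S)-2-acetoxy-3-[(2R)-2-acetoxypentadecyl]-5-hydroxy-1-methoxycyclohex-3-ene-1-carboxylate | CCCCCCCCCCCCC[C@H](CC1=C[C@@H](O)C[C@](OC)(C(=O)On2ccccc2=S)[C@H]1OC(C)=O)OC(C)=O
F2 | step 18 | (1S,4S)-2-[(2R)-2-acetoxypentadecyl]-4-hydroxy-6-methoxy-6-(phenylselanyl)cyclohex-2-en-1-yl acetate, mixture of epimers at the selenium-bearing carbon | CCCCCCCCCCCCC[C@H](CC1=C[C@@H](O)CC(OC)([Se]c2ccccc2)[C@H]1OC(C)=O)OC(C)=O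
F3 | step 11 | (2R,5R)-2-tert-butyl-5-methyl-1,3-dioxolan-4-one | C[C@H]1O[C@@H](C(C)(C)C)OC1=O
F4 | step 11 | (2S,5S)-5-bromo-2-tert-butyl-5-methyl-1,3-dioxolan-4-one | C[C@@]1(Br)O[C@@H](C(C)(C)C)OC1=O
F5 | step 11 | (2R)-2-tert-butyl-5-methylidene-1,3-dioxolan-4-one | C=C1O[C@@H](C(C)(C)C)OC1=O
F6 | step 11 | spiro adduct with (R) acetal, epimeric with 17 at the spiro carbon (lactone carbonyl cis to O3 and O6) | CCCCCCCCCCCCC[C@H](CC1=C[C@@H](OC(C)=O)C[C@]2(O[C@@H](C(C)(C)C)OC2=O)[C@H]1O[Si](C)(C)C(C)(C)C)O[Si](C)(C)C(C)(C)C
F7 | step 11 | C1-epimer of 18 (carboxylate numbering) | CCCCCCCCCCCCC[C@H](CC1=C[C@@H](O)C[C@@](O)(C(=O)OCC=C)[C@H]1O[Si](C)(C)C(C)(C)C)O[Si](C)(C)C(C)(C)C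
F8 | step 11 | C1-epimer of 19 | CCCCCCCCCCCCC[C@H](CC1=C[C@@H](OC(=O)OCC=C)C[C@@](O)(C(=O)OCC=C)[C@H]1O[Si](C)(C)C(C)(C)C)O[Si](C)(C)C(C)(C)C
F9 | step 11 | C1-epimer of 20 | CCCCCCCCCCCCC[C@H](CC1=C[C@@H](OC(=O)OCC=C)C[C@@](OC)(C(=O)OCC=C)[C@H]1O[Si](C)(C)C(C)(C)C)O[Si](C)(C)C(C)(C)C
F10 | step 11 | C1-epimer of 21 | CCCCCCCCCCCCC[C@H](CC1=C[C@@H](OC(=O)OCC=C)C[C@@](OC)(C(=O)OCC=C)[C@H]1O)O
F11 | step 11 | C1-epimer of 22 | CCCCCCCCCCCCC[C@H](CC1=C[C@@H](OC(=O)OCC=C)C[C@@](OC)(C(=O)OCC=C)[C@H]1OC(C)=O)OC(C)=O
F12 | step 11 | C1-epimer of 23 | CCCCCCCCCCCCC[C@H](CC1=C[C@@H](O)C[C@@](OC)(C(=O)O)[C@H]1OC(C)=O)OC(C)=O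
F13 | step 14 | O5-triethylsilyl ether of 18 (carboxylate numbering; ring label O3) | CCCCCCCCCCCCC[C@H](CC1=C[C@@H](O[Si](CC)(CC)CC)C[C@](O)(C(=O)OCC=C)[C@H]1O[Si](C)(C)C(C)(C)C)O[Si](C)(C)C(C)(C)C
F14 | step 14 | C1 methyl ether of F13 | CCCCCCCCCCCCC[C@H](CC1=C[C@@H](O[Si](CC)(CC)CC)C[C@](OC)(C(=O)OCC=C)[C@H]1O[Si](C)(C)C(C)(C)C)O[Si](C)(C)C(C)(C)C
F15 | step 14 | prop-2-en-1-yl (1R,2S,5S)-2-[(tert-butyldimethylsilyl)oxy]-3-{(2R)-2-[(tert-butyldimethylsilyl)oxy]pentadecyl}-5-hydroxy-1-methoxycyclohex-3-ene-1-carboxylate | CCCCCCCCCCCCC[C@H](CC1=C[C@@H](O)C[C@](OC)(C(=O)OCC=C)[C@H]1O[Si](C)(C)C(C)(C)C)O[Si](C)(C)C(C)(C)C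
F16 | step 9 | acetoxyacetaldehyde (2-oxoethyl acetate) | CC(=O)OCC=O
A1 | alternative 1 | bicyclic O6,O2′-diisopropylsilylene ketal of the O3-tert-butyldiphenylsilyl ring | CCCCCCCCCCCCC[C@H](CC1=C[C@@H](O[Si](c2ccccc2)(c2ccccc2)C(C)(C)C)C=C(OC)[C@H]1O3)O[Si]3(C(C)C)C(C)C
A2 | alternative 2 | O3-tert-butyldiphenylsilyl, O6,O2′-bis(triethylsilyl) ring | CCCCCCCCCCCCC[C@H](CC1=C[C@@H](O[Si](c2ccccc2)(c2ccccc2)C(C)(C)C)C=C(OC)[C@H]1O[Si](CC)(CC)CC)O[Si](CC)(CC)CC
A3 | alternative 3 | O3-tert-butyldimethylsilyl, O2′-triethylsilyl ring with free C6 hydroxyl | CCCCCCCCCCCCC[C@H](CC1=C[C@@H](O[Si](C)(C)C(C)(C)C)C=C(OC)[C@H]1O)O[Si](CC)(CC)CC
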